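Readings and results are calculated with made-up constants; the scatter is artificial.

Add solvolysis product and target in each earlier run, and set the sum beside the second nucleophile charged.

| setting | Wednesday's | Sunday's | Monday's | oak | maple | alder | birch |
|---|---|---|---|---|---|---|---|
| starting material | 20 mM | 10 mM | 40 mM | 20 mM | 20 mM | 20 mM | 20 mM (fed, over 2.0 h) |
| second nucleophile | 0.60 equiv | 0.60 equiv | 0.60 equiv | 0.600 equiv (in portions, 5, over 2.0 h) | 0.600 equiv | 0.600 equiv (fed, over 2.0 h) | 0.600 equiv |
| solid first nucleophile | 0.95 equiv | 0.95 equiv | 0.95 equiv | 0.950 equiv | 0.950 equiv | 0.950 equiv | 0.950 equiv |
| temperature | 55 °C | 66 °C | 55 °C | 60 °C | 60 °C |  | 60 °C |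
| remark | run made earlier | run made earlier | run made earlier | first portion at the start, last at 2.0 h | everything together at the start | the addition at 30 °C, then warmed to 60 °C; the feed brings no volume worth counting | all else is in the flask from the start; the feed brings no volume worth counting |
| time |  |  |  | 5.0 h | 5.0 h | 5.0 h | 5.0 h |

- Wednesday's (time / h: solvolysis product / %, target / %): 0.250: 17, 2; 0.500: 27, 5; 1.33: 36, 7; 3.00: 36, 6
- Sunday's (time / h: solvolysis product / %, target / %): 0.833: 52, 1; 2.00: 51, 2; 4.00: 52, 4; 6.00: 52, 3
- Monday's (time / h: solvolysis product / %, target / %): 0.500: 29, 3; 1.00: 37, 5; 2.50: 38, 7; 6.00: 36, 6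

(standard deviation of a reading: 1.5 percentage points)

- at the start none of the solid first nucleophile is in solution

* the flask that comes out highest in amount of solvolysis product, in percent of the starting material charged, or "all alike" when all lie within 1.5 percentage points (oak / maple / alder / birch / all alike)
* solvolysis product at the end, in percent of the starting material charged, oak
* solvolysis product at the end, in percent of the starting material charged, maple
* solvolysis product at the end, in percent of the starting material charged, alder
* solvolysis product at the end, in percent of the starting material charged, birch

On its plateau Wednesday's sum reads 43.0% and Monday's reads 45.0%, at twice the concentration, and both lie near 40.0%, the charge less the second nucleophile. So I take it that the second nucleophile removes starting material from these two products mole for mole. Sunday's hotter, thinner run reads 56.0%, so this mark is a lower limit. I carry one number, W = 88.0% for oak, the overflow: the share of the charge above the second nucleophile standing in the flask while the starting material goes.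

Now I run oak slowly. In the first instants the starting material turns over with just one portion present, 0.120. The next portion comes 0.500 h later. Wednesday's solvolysis product closes its gap to the plateau with a half-life of about 0.232 h, as read, which leaves 22.4% of that gap open when oak's second portion arrives. Oak runs hotter, at 60 °C, so I treat that as the high side. At the end the later portions should find little to capture. Taking Wednesday's target reading off W, I commit to about 81.0% solvolysis product for oak. Maple has the whole second nucleophile present from the start, so its mark stays near 40.0% for the sum, below my figure for oak. Alder and birch each have a steady feed, and I do not reckon them; I name oak as my choice for the highest.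

The forecast also names oak, but with 44% for oak, far from my figure, then 43% for maple, 18% for alder and 10% for birch, reasoning that “less second nucleophile meets the starting material early”.

The flasks give 81.8% for oak, 40.9% for maple, 26.3% for alder and 43.4% for birch, so oak is highest.

    second nucleophile + intermediate → other capture product (k = 18000 M⁻¹ h⁻¹, Ea = 51.0 kJ mol⁻¹)
    intermediate → solvolysis product (k = 44.0 h⁻¹, Ea = 97.0 kJ mol⁻¹)
    starting material → intermediate (k = 7.10 h⁻¹, Ea = 86.0 kJ mol⁻¹)
    first nucleophile + intermediate → target (k = 5100 M⁻¹ h⁻¹, Ea = 41.0 kJ mol⁻¹)
    solid first nucleophile ⇌ first nucleophile, rate k5*(cs5 - [first nucleophile]) while solid is left; crystals form when [first nucleophile] > cs5 (solubility = 7.50 mM, k = 0.710 h⁻¹)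
    2 second nucleophile → self-condensation product (k = 35.0 M⁻¹ h⁻¹, Ea = 60.0 kJ mol⁻¹)
    (constants at 60 °C)

In oak the starting material went first, with 97% of its turnover done by 0.500 h; other capture product ended at 13.4% and solvolysis product plus target came to 86.6%, against W of 88.0%. Oak's last portion met 0% starting material at 2.00 h, and 24.3% of the second nucleophile still stood at 5.00 h. A neighbouring flask, the same as oak but with 0.240 equiv of second nucleophile, has W of 95.2%, and its solvolysis product plus target came to 94.4%.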